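**Retrosynthetic overview**
1. Target 27 ⇐ desilylation of enone 26 ⇐ Saegusa oxidation of the enol silane from a one-carbon ring expansion (β-oxido carbenoid 1,2-alkyl shift) of cis-hydrindan-2-one 22; the five-membered ketone becomes ring A and gains C-3 with its methyl.
2. 22 ⇐ SmI2 ketyl–enone cyclisation (ring B, cis fusion, tertiary alcohol) of cyclopentenone 21 ⇐ radical conjugate addition of 5-methylhex-5-en-2-one anti to the silyloxy group of a (R)-4-silyloxycyclopentenone, then β-elimination.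
3. The halves are joined by B-alkyl Suzuki coupling of vinyl benzoxepinol 14 with iodoenone 16.
4. 14 ⇐ (6S,7S,10S)-diepoxyfarnesyl acetate 10 by one epoxonium cascade (oxepane, then cyclohexane, then acetate capture) ⇐ Shi epoxidation ⇐ farnesyl acetate from 5-bromo-2-methylpent-2-ene by two Zr-catalysed carboaluminations.
5. Ring order: oxepane and cyclohexane together (step 7), purchased five-membered template, ring B (step 13), ring A by expansion (step 14).

Assumption: the silyl group of purchased 15 is a protecting group and is not counted among its heavy atoms (C5O2 = 7).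

Abbreviations: TBS = tert-butyldimethylsilyl; TMS = trimethylsilyl; Ox = (3S,5aS,6S,7S,9aS)-3-(TBS-oxy)-7-hydroxy-2,2,5a,7-tetramethyldecahydro-1-benzoxepin-6-yl (trans-fused); Ox′ = Ox as its 7-O-TMS ether. Left half uses 1-benzoxepine locants, right half uses indene or naphthalene locants.

**Route**

Step 1
Reactants: 1 5-bromo-2-methylpent-2-ene
Product: 2 6-methylhept-5-en-1-yne
Conditions: LiC≡CH·H2NCH2CH2NH2, DMSO, 10 → 23 °C
Reagents that add atoms: lithium acetylide–ethylenediamine, [Li]C#C.NCCN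
Why: SN2 alkylation of acetylide by an unhindered primary bromide in a dipolar aprotic solvent; no stereocentre is formed.

Step 2
Reactants: 2 6-methylhept-5-en-1-yne
Product: 4 (3E)-4,8-dimethylnona-3,7-dien-1-ol, via alkenylalane 3 (not isolated)
Conditions: Me3Al, Cp2ZrCl2 (0.25 equiv), CH2Cl2, 23 °C; n-BuLi, THF, −78 °C; oxirane, −78 → 0 °C
Reagents that add atoms: trimethylaluminium, C[Al](C)C; oxirane, C1CO1
Why: Negishi Zr-catalysed carboalumination adds Me and Al syn across the alkyne, and the derived alanate opens oxirane with retention, so the trisubstituted alkene is (E).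

Step 3
Reactants: 4 (3E)-4,8-dimethylnona-3,7-dien-1-ol
Product: 5 (6E)-9-iodo-2,6-dimethylnona-2,6-diene
Conditions: I2, PPh3, imidazole, CH2Cl2, 0 °C
Reagents that add atoms: iodine, II
Why: Appel iodination of a primary alcohol; alkene geometry is untouched.

Step 4
Reactants: 5 (6E)-9-iodo-2,6-dimethylnona-2,6-diene
Product: 6 (5E)-6,10-dimethylundeca-5,9-dien-1-yne
Conditions: LiC≡CH·H2NCH2CH2NH2, DMSO, 23 °C
Reagents that add atoms: lithium acetylide–ethylenediamine, [Li]C#C.NCCN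
Why: SN2 alkylation of acetylide by the primary iodide, as in step 1.

Step 5
Reactants: 6 (5E)-6,10-dimethylundeca-5,9-dien-1-yne
Product: 9 (2E,6E)-farnesyl acetate, via alkenylalane 7 (not isolated), via lithium farnesolate 8 (not isolated)
Conditions: Me3Al, Cp2ZrCl2 (0.25 equiv), CH2Cl2, 23 °C; n-BuLi, THF, −78 °C; (CH2O)n, 0 → 23 °C; Ac2O, DMAP, 23 °C
Reagents that add atoms: trimethylaluminium, C[Al](C)C; formaldehyde (as paraformaldehyde), C=O; acetic anhydride, CC(=O)OC(C)=O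
Why: a second Negishi carboalumination sets the (2E) alkene, the alanate is hydroxymethylated with retention, and the alkoxide is acetylated in the same flask.

Step 6
Reactants: 9 (2E,6E)-farnesyl acetate
Product: 10 (6S,7S,10S)-6,7:10,11-diepoxyfarnesyl acetate
Conditions: L-fructose-derived enantiomer of the Shi ketone (0.3 equiv), KHSO5 (as 2KHSO5·KHSO4·K2SO4), K2CO3, Bu4NHSO4, MeCN–CH2(OMe)2–aq. Na2B4O7, 0 °C
Reagents that add atoms: potassium peroxymonosulfate, [K+].[O-]S(=O)(=O)OO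
Why: Shi asymmetric epoxidation, in which the chiral dioxirane oxidises the two electron-rich trisubstituted alkenes through a spiro transition state (this ketone enantiomer gives S,S and S) while the alkene deactivated by the allylic acetate is left.

Step 7
Reactants: 10 (6S,7S,10S)-6,7:10,11-diepoxyfarnesyl acetate
Product: 12 (3S,5aS,6R,7S,9aS)-3-(TBS-oxy)-6-(hydroxymethyl)-2,2,5a,7-tetramethyldecahydro-1-benzoxepin-7-ol, via dioxanylium triflate 11 (not isolated)
Conditions: TBSOTf (1.1 equiv), 2,6-di-tert-butyl-4-methylpyridine, CH2Cl2, −78 °C; then K2CO3, MeOH–H2O, 23 °C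
Reagents that add atoms: tert-butyldimethylsilyl triflate, CC(C)(C)[Si](C)(C)OS(=O)(=O)C(F)(F)F
Why: Proposed new method: O-silylation of the terminal epoxide lets the internal epoxide oxygen attack its tertiary carbon (oxepane, C-3 retained), the bicyclic epoxonium is opened with inversion at C-5a by the (E)-alkene through a chair (trans fusion, C-9a retained, C-6 set), and the tertiary cation is captured anti by the acetate carbonyl as trans-fused dioxanylium 11, which water and methanolysis unmask as the equatorial C-7 hydroxyl; the closest known reaction types are silyl-triflate epoxonium oxa/carbacyclisations of diepoxy alkenes with enol-silane or allylsilane terminators and acetoxonium capture in acid cyclisation of farnesyl acetate, not yet combined.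

Step 8
Reactants: 12 diol
Product: 13 (3S,5aS,6S,7S,9aS)-3-(TBS-oxy)-7-hydroxy-2,2,5a,7-tetramethyldecahydro-1-benzoxepine-6-carbaldehyde
Conditions: TEMPO (0.1 equiv), PhI(OAc)2, CH2Cl2, 23 °C
Reagents that add atoms: none
Why: oxoammonium (TEMPO) oxidation takes the primary alcohol to the aldehyde and cannot touch the tertiary alcohol; neutral conditions spare the α-stereocentre.

Step 9
Reactants: 13 hydroxy aldehyde
Product: 14 (3S,5aS,6S,7S,9aS)-3-(TBS-oxy)-6-ethenyl-2,2,5a,7-tetramethyldecahydro-1-benzoxepin-7-ol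
Conditions: Zn, CH2Br2, TiCl4, THF–CH2Cl2, 0 → 23 °C
Reagents that add atoms: dibromomethane, BrCBr
Why: Lombardo–Takai methylenation is non-basic, so the β-hydroxy aldehyde neither epimerises at C-6 nor undergoes retro-aldol cleavage.

Step 10
Reactants: 15 (4R)-4-(TBS-oxy)cyclopent-2-en-1-one
Product: 16 (4R)-4-(TBS-oxy)-2-iodocyclopent-2-en-1-one
Conditions: I2, pyridine, CH2Cl2, 0 → 23 °C
Reagents that add atoms: iodine, II
Why: Johnson α-iodination of an enone by pyridine conjugate addition, iodination and elimination; C-4 is untouched.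

Step 11
Reactants: 14 vinyl benzoxepinol; 16 iodoenone
Product: 18 (4R)-4-(TBS-oxy)-2-(2-Ox-ethyl)cyclopent-2-en-1-one, via B-alkyl-9-BBN 17 (not isolated)
Conditions: 9-BBN (3 equiv), THF, 23 → 50 °C; then 16, PdCl2(dppf) (5 mol%), Ph3As, Cs2CO3, DMF–H2O, 23 °C
Reagents that add atoms: none
Why: anti-Markovnikov hydroboration of the terminal vinyl group and B-alkyl Suzuki–Miyaura coupling with the α-iodoenone join the halves under conditions that tolerate the β-silyloxy enone and the free tertiary alcohol.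

Step 12
Reactants: 18 coupled enone; 19 5-methylhex-5-en-2-one
Product: 21 (4S)-4-(2-methyl-5-oxohexan-2-yl)-5-(2-Ox-ethyl)cyclopent-2-en-1-one (C-5 epimers), via silyloxy ketone 20 (not isolated)
Conditions: Fe(acac)3 (0.3 equiv), PhSiH3, 19 (4 equiv), EtOH–HOCH2CH2OH, 60 °C; then DBU, CH2Cl2, 0 °C
Reagents that add atoms: none
Why: iron-hydride hydrogen-atom transfer to the 1,1-disubstituted alkene of 19 gives a tertiary radical that adds (Giese-type olefin cross-coupling) to the enone β-carbon anti to the adjacent silyloxy group, which sets the future C-4a, and E1cB loss of silanol then transposes the enone.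

Step 13
Reactants: 21 cyclopentenone
Product: 22 (3aS,4S,7aS)-4-hydroxy-4,7,7-trimethyl-1-(2-Ox-ethyl)octahydro-2H-inden-2-one (C-1 epimers)
Conditions: SmI2 (2.5 equiv), t-BuOH, THF–HMPA, −78 → 0 °C
Reagents that add atoms: none
Why: SmI2 ketyl–olefin 6-exo cyclisation, in which the ketyl is delivered to the enone β-carbon from the face of its tether (cis ring fusion) with the samarium-bound oxygen anti to the enone α-carbon, so the tertiary hydroxyl ends trans to the ring CH2 and cis to both ring-fusion hydrogens.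

Step 14
Reactants: 22 cis-hydrindan-2-one
Product: 25 (4aR,8S,8aS)-3,5,5,8-tetramethyl-4-(2-Ox′-ethyl)-2,8-bis(TMS-oxy)-1,4,4a,5,6,7,8,8a-octahydronaphthalene (C-4 epimers), via dibromo carbinol 23 (not isolated), via lithium enolate 24 (not isolated)
Conditions: CH3CHBr2, LiN(iPr)2 (5 equiv each), THF, −100 °C; n-BuLi (6 equiv), −100 → 0 °C; Me3SiCl, Et3N, −78 → 23 °C
Reagents that add atoms: 1,1-dibromoethane, CC(Br)Br; chlorotrimethylsilane, C[Si](C)(C)Cl
Why: Taguchi–Nozaki β-oxido carbenoid ring enlargement, in which bromine–lithium exchange on adduct 23 triggers a 1,2-shift of the more substituted α-carbon (C-1) to the carbenoid carbon with loss of LiBr and gives the six-membered, regiodefined enolate 24 carrying the new methyl-bearing carbon, trapped on O (the tertiary alkoxides are silylated too); the ring-fusion centres are not touched.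

Step 15
Reactants: 25 enol silane
Product: 26 (4aR,8S,8aS)-3,5,5,8-tetramethyl-4-(2-Ox′-ethyl)-8-(TMS-oxy)-4a,5,6,7,8,8a-hexahydronaphthalen-2(1H)-one
Conditions: Pd(OAc)2 (10 mol%), O2 (1 atm), DMSO, 40 °C
Reagents that add atoms: none
Why: Saegusa–Ito oxidation, in which the oxo-π-allyl palladium species from the regiodefined enol silane undergoes β-hydride elimination into the ring to the tetrasubstituted 2-methyl enone; C-4 becomes sp2 and C-4a is not epimerised under these neutral conditions.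

Step 16
Reactants: 26 silylated enone
Product: 27 target
Conditions: HF·pyridine, THF, 0 → 23 °C
Reagents that add atoms: none
Why: fluoride-driven cleavage of the secondary TBS ether and both tertiary TMS ethers under mildly acidic conditions that leave the enone, the γ-stereocentre and the tertiary alcohols intact.

**Compound list**
1 | 5-bromo-2-methylpent-2-ene | CC(C)=CCCBr | starting material
2 | 6-methylhept-5-en-1-yne | CC(C)=CCCC#C | intermediate
3 | (1E)-(2,6-dimethylhepta-1,5-dien-1-yl)dimethylalane | CC(C)=CCC/C(C)=C/[Al](C)C | intermediate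
4 | (3E)-4,8-dimethylnona-3,7-dien-1-ol | CC(C)=CCC/C(C)=C/CCO | intermediate
5 | (6E)-9-iodo-2,6-dimethylnona-2,6-diene | CC(C)=CCC/C(C)=C/CCI | intermediate
6 | (5E)-6,10-dimethylundeca-5,9-dien-1-yne | CC(C)=CCC/C(C)=C/CCC#C | intermediate
7 | (1E,5E)-dimethyl(2,6,10-trimethylundeca-1,5,9-trien-1-yl)alane | CC(C)=CCC/C(C)=C/CC/C(C)=C/[Al](C)C | intermediate
8 | lithium (2E,6E)-3,7,11-trimethyldodeca-2,6,10-trien-1-olate (aluminate-bound in the flask) | CC(C)=CCC/C(C)=C/CC/C(C)=C/C[O-].[Li+] | intermediate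
9 | (2E,6E)-3,7,11-trimethyldodeca-2,6,10-trien-1-yl acetate | CC(C)=CCC/C(C)=C/CC/C(C)=C/COC(C)=O | intermediate
10 | (2E)-5-[(2S,3S)-3-{2-[(2S)-3,3-dimethyloxiran-2-yl]ethyl}-3-methyloxiran-2-yl]-3-methylpent-2-en-1-yl acetate | CC(=O)OC/C=C(\C)CC[C@@H]1O[C@@]1(C)CC[C@@H]1OC1(C)C | intermediate
11 | trans-fused 2-methyl-1,3-dioxan-2-ylium triflate bridging O-7 and the C-6 CH2O of 12 (3-O-TBS; centres as in 12) | C[C+]1OC[C@H]2[C@]3(C)CC[C@H](O[Si](C)(C)C(C)(C)C)C(C)(C)O[C@H]3CC[C@]2(C)O1.[O-]S(=O)(=O)C(F)(F)F | intermediate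
12 | (3S,5aS,6R,7S,9aS)-3-[(tert-butyldimethylsilyl)oxy]-6-(hydroxymethyl)-2,2,5a,7-tetramethyldecahydro-1-benzoxepin-7-ol | OC[C@H]1[C@]2(C)CC[C@H](O[Si](C)(C)C(C)(C)C)C(C)(C)O[C@H]2CC[C@]1(C)O | intermediate
13 | (3S,5aS,6S,7S,9aS)-3-[(tert-butyldimethylsilyl)oxy]-7-hydroxy-2,2,5a,7-tetramethyldecahydro-1-benzoxepine-6-carbaldehyde | O=C[C@H]1[C@]2(C)CC[C@H](O[Si](C)(C)C(C)(C)C)C(C)(C)O[C@H]2CC[C@]1(C)O | intermediate
14 | (3S,5aS,6S,7S,9aS)-3-[(tert-butyldimethylsilyl)oxy]-6-ethenyl-2,2,5a,7-tetramethyldecahydro-1-benzoxepin-7-ol | C=C[C@H]1[C@]2(C)CC[C@H](O[Si](C)(C)C(C)(C)C)C(C)(C)O[C@H]2CC[C@]1(C)O | intermediate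
15 | (4R)-4-[(tert-butyldimethylsilyl)oxy]cyclopent-2-en-1-one | O=C1C=C[C@H](O[Si](C)(C)C(C)(C)C)C1 | starting material
16 | (4R)-4-[(tert-butyldimethylsilyl)oxy]-2-iodocyclopent-2-en-1-one | O=C1C(I)=C[C@H](O[Si](C)(C)C(C)(C)C)C1 | intermediate
17 | 9-(2-Ox-ethyl)-9-borabicyclo[3.3.1]nonane | C1CC2CCCC(C1)B2CC[C@H]1[C@]2(C)CC[C@H](O[Si](C)(C)C(C)(C)C)C(C)(C)O[C@H]2CC[C@]1(C)O | intermediate
18 | (4R)-4-[(tert-butyldimethylsilyl)oxy]-2-(2-Ox-ethyl)cyclopent-2-en-1-one | O=C1C(CC[C@H]2[C@]3(C)CC[C@H](O[Si](C)(C)C(C)(C)C)C(C)(C)O[C@H]3CC[C@]2(C)O)=C[C@H](O[Si](C)(C)C(C)(C)C)C1 | intermediate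
19 | 5-methylhex-5-en-2-one | CC(=C)CCC(C)=O | starting material
20 | (3S,4R)-4-[(tert-butyldimethylsilyl)oxy]-3-(2-methyl-5-oxohexan-2-yl)-2-(2-Ox-ethyl)cyclopentan-1-one (C-2 epimers) | O=C1C(CC[C@H]2[C@]3(C)CC[C@H](O[Si](C)(C)C(C)(C)C)C(C)(C)O[C@H]3CC[C@]2(C)O)[C@@H](C(C)(C)CCC(C)=O)[C@H](O[Si](C)(C)C(C)(C)C)C1 | intermediate
21 | (4S)-4-(2-methyl-5-oxohexan-2-yl)-5-(2-Ox-ethyl)cyclopent-2-en-1-one (C-5 epimers) | O=C1C=C[C@H](C(C)(C)CCC(C)=O)C1CC[C@H]2[C@]3(C)CC[C@H](O[Si](C)(C)C(C)(C)C)C(C)(C)O[C@H]3CC[C@]2(C)O | intermediate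
22 | (3aS,4S,7aS)-4-hydroxy-4,7,7-trimethyl-1-(2-Ox-ethyl)octahydro-2H-inden-2-one (cis-fused; C-1 epimers) | O=C1C[C@@H]2[C@@](C)(O)CCC(C)(C)[C@@H]2C1CC[C@H]3[C@]4(C)CC[C@H](O[Si](C)(C)C(C)(C)C)C(C)(C)O[C@H]4CC[C@]3(C)O | intermediate
23 | 2-(1,1-dibromoethyl)-4,7,7-trimethyl-1-(2-Ox-ethyl)octahydro-1H-indene-2,4-diol (C-3a, C-4, C-7a as in 22; lithium alkoxide in the flask) | CC(Br)(Br)C1(O)C[C@@H]2[C@@](C)(O)CCC(C)(C)[C@@H]2C1CC[C@H]3[C@]4(C)CC[C@H](O[Si](C)(C)C(C)(C)C)C(C)(C)O[C@H]4CC[C@]3(C)O | intermediate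
24 | trilithium salt of (4aR,8S,8aS)-8-hydroxy-3,5,5,8-tetramethyl-4-(2-Ox-ethyl)-1,4,4a,5,6,7,8,8a-octahydronaphthalen-2-ol (enolate and two alkoxides; C-4 epimers) | CC1=C(O[Li])C[C@@H]2[C@@](C)(O[Li])CCC(C)(C)[C@@H]2C1CC[C@H]3[C@]4(C)CC[C@H](O[Si](C)(C)C(C)(C)C)C(C)(C)O[C@H]4CC[C@]3(C)O[Li] | intermediate
25 | (4aR,8S,8aS)-3,5,5,8-tetramethyl-4-(2-Ox′-ethyl)-2,8-bis[(trimethylsilyl)oxy]-1,4,4a,5,6,7,8,8a-octahydronaphthalene (C-4 epimers) | CC1=C(O[Si](C)(C)C)C[C@@H]2[C@@](C)(O[Si](C)(C)C)CCC(C)(C)[C@@H]2C1CC[C@H]3[C@]4(C)CC[C@H](O[Si](C)(C)C(C)(C)C)C(C)(C)O[C@H]4CC[C@]3(C)O[Si](C)(C)C | intermediate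
26 | (4aR,8S,8aS)-4-{2-[(3S,5aS,6S,7S,9aS)-3-[(tert-butyldimethylsilyl)oxy]-2,2,5a,7-tetramethyl-7-[(trimethylsilyl)oxy]decahydro-1-benzoxepin-6-yl]ethyl}-3,5,5,8-tetramethyl-8-[(trimethylsilyl)oxy]-4a,5,6,7,8,8a-hexahydronaphthalen-2(1H)-one | CC1=C(CC[C@H]2[C@]3(C)CC[C@H](O[Si](C)(C)C(C)(C)C)C(C)(C)O[C@H]3CC[C@]2(C)O[Si](C)(C)C)[C@@H]2[C@H](CC1=O)[C@@](C)(O[Si](C)(C)C)CCC2(C)C | intermediate
27 | (4aR,8S,8aS)-4-{2-[(3S,5aS,6S,7S,9aS)-3,7-dihydroxy-2,2,5a,7-tetramethyldecahydro-1-benzoxepin-6-yl]ethyl}-8-hydroxy-3,5,5,8-tetramethyl-4a,5,6,7,8,8a-hexahydronaphthalen-2(1H)-one | CC1=C(CC[C@H]2[C@]3(C)CC[C@H](O)C(C)(C)O[C@H]3CC[C@]2(C)O)[C@@H]2[C@H](CC1=O)[C@@](C)(O)CCC2(C)C | target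

**Step count**
Total: 16 steps. Longest linear sequence: 15 steps (steps 1–9, then 11–16); step 10 is the only off-line step.

**Three steps most likely to fail**

Step 7 (the proposed new cascade). The allylic acetate alkene is a weak terminator and the tertiary cation may lose a proton before the acetate captures it. The fallback uses known chemistry and sets out from 10: the same silyl-triflate oxa/carbacyclisation is allowed to end by proton loss, as is known for simple alkene terminators, giving the bicyclic alkene acetate F1 (endocyclic isomer drawn; the exocyclic isomer accompanies it). Mukaiyama hydration (Co(acac)2, PhSiH3, O2, i-PrOH) takes both isomers through the same tertiary radical, which is oxygenated on the face away from the axial C-5a methyl, to the hydroxy acetate F2. K2CO3 in MeOH then returns to the route at 12.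

Step 13 (ketyl–enone cyclisation). The cis fusion is forced, but the configuration of the tertiary carbinol rests on the oxygen-anti preference, and simple enone reduction can compete. The fallback sets out from 21: kinetic enolisation of the methyl ketone (KN(SiMe3)2, PhNTf2, −78 °C) gives the enol triflate F3. Reductive Heck cyclisation (Pd(OAc)2, PPh3, HCO2Na, DMF, 60 °C) closes ring B to the cis-fused exo-methylene ketone F4. Mukaiyama hydration then delivers the hydroxyl on the convex face, cis to both ring-fusion hydrogens, and returns to the route at 22.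

Step 14 (ring expansion). It relies on the more substituted α-carbon migrating in a hindered α-methyl carbenoid, and the ketone may enolise instead of adding. The fallback fixes the regiochemistry through the enol ether and sets out from 22: Me3SiCl, NaI, Et3N in MeCN gives the thermodynamic, more substituted silyl enol ether F5 (tertiary alcohols silylated as well). Ethylidene transfer (Et2Zn, CH3CHI2) gives the siloxycyclopropane F6. FeCl3 in DMF cleaves the internal cyclopropane bond to the ring-expanded β-chloro ketone F7, and NaOAc in MeOH eliminates HCl (Ito–Saegusa ring expansion), returning to the route at 26.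

**Further compounds**
F1 | step 7 | {(3S,5aS,9aS)-3-[(tert-butyldimethylsilyl)oxy]-2,2,5a,7-tetramethyl-2,3,4,5,5a,6,9,9a-octahydro-1-benzoxepin-6-yl}methyl acetate (C-6 as in 12; 7-ene shown) | CC(=O)OC[C@H]1[C@]2(C)CC[C@H](O[Si](C)(C)C(C)(C)C)C(C)(C)O[C@H]2CC=C1C
F2 | step 7 | {(3S,5aS,6R,7S,9aS)-3-[(tert-butyldimethylsilyl)oxy]-7-hydroxy-2,2,5a,7-tetramethyldecahydro-1-benzoxepin-6-yl}methyl acetate | CC(=O)OC[C@H]1[C@]2(C)CC[C@H](O[Si](C)(C)C(C)(C)C)C(C)(C)O[C@H]2CC[C@]1(C)O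
F3 | step 13 | 5-methyl-5-[4-oxo-5-(2-Ox-ethyl)cyclopent-2-en-1-yl]hex-1-en-2-yl trifluoromethanesulfonate (ring stereocentre as in 21) | O=C1C=C[C@H](C(C)(C)CCC(=C)OS(=O)(=O)C(F)(F)F)C1CC[C@H]2[C@]3(C)CC[C@H](O[Si](C)(C)C(C)(C)C)C(C)(C)O[C@H]3CC[C@]2(C)O
F4 | step 13 | cis-fused 7,7-dimethyl-4-methylidene-1-(2-Ox-ethyl)octahydro-2H-inden-2-one (ring fusion as in 22) | O=C1C[C@@H]2C(=C)CCC(C)(C)[C@@H]2C1CC[C@H]3[C@]4(C)CC[C@H](O[Si](C)(C)C(C)(C)C)C(C)(C)O[C@H]4CC[C@]3(C)O
F5 | step 14 | cis-fused 4,7,7-trimethyl-1-(2-Ox′-ethyl)-2,4-bis[(trimethylsilyl)oxy]-3a,4,5,6,7,7a-hexahydro-3H-indene (C-1/C-2 enol ether; centres as in 22) | C[Si](C)(C)OC=1C[C@@H]2[C@@](C)(O[Si](C)(C)C)CCC(C)(C)[C@@H]2C=1CC[C@H]3[C@]4(C)CC[C@H](O[Si](C)(C)C(C)(C)C)C(C)(C)O[C@H]4CC[C@]3(C)O[Si](C)(C)C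
F6 | step 14 | siloxycyclopropane from F5, with a CH(CH3) bridge across C-1 and C-2 of the hydrindane | C[Si](C)(C)OC12C[C@@H]3[C@@](C)(O[Si](C)(C)C)CCC(C)(C)[C@@H]3C1(CC[C@H]4[C@]5(C)CC[C@H](O[Si](C)(C)C(C)(C)C)C(C)(C)O[C@H]5CC[C@]4(C)O[Si](C)(C)C)C2C
F7 | step 14 | 4-chloro-3,5,5,8-tetramethyl-4-(2-Ox′-ethyl)-8-[(trimethylsilyl)oxy]octahydronaphthalen-2(1H)-one (C-4a, C-8, C-8a as in 26) | CC1C(=O)C[C@@H]2[C@@](C)(O[Si](C)(C)C)CCC(C)(C)[C@@H]2C1(Cl)CC[C@H]3[C@]4(C)CC[C@H](O[Si](C)(C)C(C)(C)C)C(C)(C)O[C@H]4CC[C@]3(C)O[Si](C)(C)C
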